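**Plan**

- Retrosynthesis: the 3-(hydroxymethyl)-5-ylidenefuran-2(5H)-one is cut at its exocyclic C=C (back to a lactol), then at the lactone C2=O and lactol C5–O bonds. Its C2–C5 and ring oxygen are those of a 5-alkyl-3-(oxymethyl)furan oxidised at the free α-carbon, which carries SiMe3; the second furan ring at the far chain end stays as it is.
- The chain is cut at the furan C5–CH2 bond and at the two allylic C–C bonds that flank a geranyl unit (C8–CH2 of the chiral piece, C1–CH2 of the furylmethyl piece).
- Forward: 3-furanmethanol gives the C2-silylated, O-protected furan; C5 is alkylated with the iodide from (S)-2-methylbutane-1,4-diol; the side chain becomes a Grignard reagent and is joined by copper catalysis to 8-bromogeranyl acetate, then to 3-furylmethylmagnesium chloride.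
- The lactone is the only ring formed (step 13, singlet oxygen on the silylfuran); lactol dehydration and desilylation finish the route.
- Stereochemistry: the single stereocentre is bought with the diol and is never a reacting carbon; both E-alkenes come from geranyl acetate and survive the couplings; the Z-ylidene arises in the dehydration as the more stable isomer.

Key step: step 13

Remark on the chemistry: lactol 25 is expected as both C5 epimers and is used as such. The configuration at the methyl-bearing carbon is the same throughout; its descriptor reads (R) in 13 and 17 only because Br and Mg change the CIP ranking. TBS = tert-butyldimethylsilyl, TBDPS = tert-butyldiphenylsilyl.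

**Route**

Step 1
Reactants: 1 furan-3-ylmethanol
Product: 4 [2-(trimethylsilyl)furan-3-yl]methanol, via dilithio species 2 (not isolated), via bis-silylated furan 3 (not isolated)
Conditions: n-BuLi (2.2 equiv), THF, −78 → 0 °C; Me3SiCl (2.4 equiv), −78 → 20 °C; K2CO3, MeOH, 20 °C
Reagents that add atoms: chlorotrimethylsilane, C[Si](C)(C)Cl
Why: Alkoxide-directed lithiation places the second lithium on the adjacent α-carbon C2, both anionic sites are silylated, and mild methanolysis cleaves only the labile O–SiMe3 bond.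

Step 2
Reactants: 4 [2-(trimethylsilyl)furan-3-yl]methanol
Product: 5 tert-butyl(diphenyl){[2-(trimethylsilyl)furan-3-yl]methoxy}silane
Conditions: t-BuPh2SiCl, imidazole, DMF, 0 → 20 °C
Reagents that add atoms: tert-butyl(chloro)diphenylsilane, CC(C)(C)[Si](Cl)(c1ccccc1)c1ccccc1
Why: Imidazole-promoted silyl ether formation; the bulky TBDPS ether is a poor directing group for lithiation, outlasts the weak-acid removal of a TBS ether in step 6 and is cleaved by fluoride at the end.

Step 3
Reactants: 6 (S)-2-methylbutane-1,4-diol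
Product: 7 (S)-4-(tert-butyldimethylsilyloxy)-2-methylbutan-1-ol
Conditions: t-BuMe2SiCl (0.95 equiv), Et3N, 4-(dimethylamino)pyridine (5 mol%), CH2Cl2, −40 °C
Reagents that add atoms: tert-butyl(chloro)dimethylsilane, CC(C)(C)[Si](C)(C)Cl
Why: Sterically controlled monosilylation, in which the unbranched C4 hydroxyl should react faster than the C1 hydroxyl next to the methyl-bearing carbon; regioisomer and bis-ether are removed by chromatography and the stereocentre is untouched.

Step 4
Reactants: 7 (S)-4-(tert-butyldimethylsilyloxy)-2-methylbutan-1-ol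
Product: 8 tert-butyl{[(3S)-4-iodo-3-methylbutyl]oxy}dimethylsilane
Conditions: I2, PPh3, imidazole, CH2Cl2, 0 → 20 °C
Reagents that add atoms: iodine, [I][I]
Why: Appel-type iodination (Garegg–Samuelsson conditions) by SN2 displacement of the alkoxyphosphonium at a primary carbon; imidazole buffers the acid so the silyl ether stays, and the β-stereocentre is not involved.

Step 5
Reactants: 5 tert-butyl(diphenyl){[2-(trimethylsilyl)furan-3-yl]methoxy}silane; 8 tert-butyl{[(3S)-4-iodo-3-methylbutyl]oxy}dimethylsilane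
Product: 10 5-[(2S)-4-(tert-butyldimethylsilyloxy)-2-methylbutyl]-3-[(tert-butyldiphenylsilyloxy)methyl]-2-(trimethylsilyl)furan, via 5-lithiofuran 9 (not isolated)
Conditions: n-BuLi (1.05 equiv), THF, −78 → 0 °C; DMPU, 8 (0.8 equiv), −78 → 20 °C
Reagents that add atoms: none
Why: α-Lithiation of the furan at C5, the only free α-position since C2 is blocked by silicon, followed by SN2 alkylation of the 2-furyllithium by the primary iodide in THF/DMPU; the reaction occurs at CH2, so the configuration is kept.

Step 6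
Reactants: 10 5-[(2S)-4-(tert-butyldimethylsilyloxy)-2-methylbutyl]-3-[(tert-butyldiphenylsilyloxy)methyl]-2-(trimethylsilyl)furan
Product: 11 (3S)-4-{4-[(tert-butyldiphenylsilyloxy)methyl]-5-(trimethylsilyl)furan-2-yl}-3-methylbutan-1-ol
Conditions: pyridinium p-toluenesulfonate (0.2 equiv), MeOH, 20 °C
Reagents that add atoms: none
Why: Acid-catalysed methanolysis (selective desilylation) removes the primary TBS ether much faster than the TBDPS ether, and the acid is too weak for ipso-protodesilylation of the furylsilane.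

Step 7
Reactants: 11 (3S)-4-{4-[(tert-butyldiphenylsilyloxy)methyl]-5-(trimethylsilyl)furan-2-yl}-3-methylbutan-1-ol
Product: 13 5-[(2R)-4-bromo-2-methylbutyl]-3-[(tert-butyldiphenylsilyloxy)methyl]-2-(trimethylsilyl)furan, via mesylate 12 (not isolated)
Conditions: MsCl, Et3N, CH2Cl2, 0 °C; LiBr, acetone, 45 °C
Reagents that add atoms: lithium bromide, [Li+].[Br-] (methanesulfonyl chloride, CS(=O)(=O)Cl, supplies only the mesyl group of 12)
Why: Mesylation followed by Finkelstein-type SN2 displacement at an unbranched primary carbon; no electrophilic halogen is present, so ipso-halodesilylation of the furan cannot occur.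

Step 8
Reactants: 14 geranyl acetate
Product: 15 (2E,6E)-8-hydroxy-3,7-dimethylocta-2,6-dien-1-yl acetate
Conditions: SeO2 (10 mol%), t-BuOOH (70% in H2O, 3 equiv), 2-hydroxybenzoic acid (10 mol%), CH2Cl2, 20 °C
Reagents that add atoms: tert-butyl hydroperoxide, CC(C)(C)OO (terminal oxidant; the oxygen is passed on through SeO2, O=[Se]=O)
Why: Riley-type allylic oxidation in its catalytic form (ene reaction, then [2,3]-sigmatropic shift) attacks the (E)-methyl of the terminal, more electron-rich alkene, while the acetate deactivates the 2,3-alkene; the mechanism fixes the E geometry.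

Step 9
Reactants: 15 (2E,6E)-8-hydroxy-3,7-dimethylocta-2,6-dien-1-yl acetate
Product: 16 (2E,6E)-8-bromo-3,7-dimethylocta-2,6-dien-1-yl acetate
Conditions: PBr3 (0.4 equiv), Et2O, −10 °C
Reagents that add atoms: phosphorus tribromide, BrP(Br)Br
Why: Deoxybromination by SN2 attack of bromide on the phosphite ester at the primary allylic carbon, which at low temperature should proceed without allylic transposition or loss of the acetate.

Step 10
Reactants: 13 5-[(2R)-4-bromo-2-methylbutyl]-3-[(tert-butyldiphenylsilyloxy)methyl]-2-(trimethylsilyl)furan; 16 (2E,6E)-8-bromo-3,7-dimethylocta-2,6-dien-1-yl acetate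
Product: 18 (2E,6E,11S)-12-{4-[(tert-butyldiphenylsilyloxy)methyl]-5-(trimethylsilyl)furan-2-yl}-3,7,11-trimethyldodeca-2,6-dien-1-yl acetate, via Grignard reagent 17 (not isolated)
Conditions: Mg, THF, 40 °C; 16, Li2CuCl4 (3 mol%), THF, −78 → −20 °C
Reagents that add atoms: none
Why: Copper-catalysed Grignard cross-coupling of Kochi type, in which the allylic bromide should react at its primary carbon at low temperature in THF while the allylic acetate and its carbonyl are inert; the E-alkenes and the remote stereocentre are not affected.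

Step 11
Reactants: 1 furan-3-ylmethanol
Product: 19 3-(chloromethyl)furan
Conditions: SOCl2, pyridine, Et2O, 0 °C
Reagents that add atoms: thionyl chloride, O=S(Cl)Cl
Why: Deoxychlorination through the chlorosulfite with SN2 attack of chloride; pyridine takes up HCl and protects the acid-sensitive furan.

Step 12
Reactants: 19 3-(chloromethyl)furan; 18 (2E,6E,11S)-12-{4-[(tert-butyldiphenylsilyloxy)methyl]-5-(trimethylsilyl)furan-2-yl}-3,7,11-trimethyldodeca-2,6-dien-1-yl acetate
Product: 21 3-[(tert-butyldiphenylsilyloxy)methyl]-5-[(2S,6E,10E)-13-(furan-3-yl)-2,6,10-trimethyltrideca-6,10-dien-1-yl]-2-(trimethylsilyl)furan, via furylmethyl Grignard reagent 20 (not isolated)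
Conditions: Mg, THF, 0 °C (19, 3 equiv); 18, Li2CuCl4 (5 mol%), THF, −20 → 0 °C
Reagents that add atoms: none
Why: A second copper-catalysed Grignard coupling, now with the allylic acetate as leaving group; substitution should occur at the primary carbon because the other allyl terminus is fully substituted, the E geometry is kept, and under copper catalysis the furylmethyl reagent reacts through its CH2 carbon.

Step 13
Reactants: 21 3-[(tert-butyldiphenylsilyloxy)methyl]-5-[(2S,6E,10E)-13-(furan-3-yl)-2,6,10-trimethyltrideca-6,10-dien-1-yl]-2-(trimethylsilyl)furan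
Product: 25 3-[(tert-butyldiphenylsilyloxy)methyl]-5-[(2S,6E,10E)-13-(furan-3-yl)-2,6,10-trimethyltrideca-6,10-dien-1-yl]-5-hydroxyfuran-2(5H)-one (both C5 epimers), via endoperoxide 22 (not isolated), via silyl oxoenoate 23 (not isolated), via keto acid 24 (not isolated)
Conditions: O2, visible light, 5,10,15,20-tetraphenylporphyrin (1 mol%), CH2Cl2, −78 °C, irradiation stopped at about one equivalent of O2 uptake; H2O, −78 → 20 °C
Reagents that add atoms: dioxygen (used as singlet oxygen), O=O
Why: Singlet oxygen adds across C2 and C5 of the silylated furan in a [4+2] cycloaddition to give endoperoxide 22; the SiMe3 group then shifts from C2 to the neighbouring peroxide oxygen as the O–O bond breaks (a Baeyer–Villiger-like 1,2-shift), which opens the bicycle to silyl (Z)-4-oxo-2-enoate 23 and puts the future carbonyl on the carbon that carried silicon. Water cleaves the silyl ester, and the carboxyl oxygen of keto acid 24 adds to the cis-placed ketone (5-exo-trig) to close the lactone ring as lactol 25, so the lactone C=O and the lactol C–O are the two new bonds. The closest known reaction type is the sensitised photooxygenation of 2-trimethylsilylfurans to 5-hydroxyfuran-2(5H)-ones. No stereocentre is controlled: the lactol carbon forms as both epimers and becomes sp2 in step 14, and the methyl-bearing centre is a bystander. The step needs selectivity for the 2,3,5-trisubstituted silylfuran over the 3-monoalkylfuran and the two trisubstituted alkenes; this rests on the higher electron density of the α,α′-disubstituted ring, which is expected to take up singlet oxygen clearly faster than a β-monoalkylfuran and far faster than the alkenes undergo the ene reaction, on the low temperature, and on stopping short of full conversion with recovery of 21.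

Step 14
Reactants: 25 3-[(tert-butyldiphenylsilyloxy)methyl]-5-[(2S,6E,10E)-13-(furan-3-yl)-2,6,10-trimethyltrideca-6,10-dien-1-yl]-5-hydroxyfuran-2(5H)-one
Product: 27 (5Z)-3-[(tert-butyldiphenylsilyloxy)methyl]-5-[(2S,6E,10E)-13-(furan-3-yl)-2,6,10-trimethyltrideca-6,10-dien-1-ylidene]furan-2(5H)-one, via lactol mesylate 26 (not isolated)
Conditions: MsCl, Et3N, CH2Cl2, −30 → 0 °C
Reagents that add atoms: none
Why: Lactol dehydration by sulfonylation and E1-type elimination: the sulfonate leaves from the acylal carbon and Et3N removes an exocyclic CH2 proton; the Z isomer is expected because the chain then lies beside the ring oxygen and avoids A(1,3) strain against C4–H, and the weak amine base should not epimerise the new allylic stereocentre.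

Step 15
Reactants: 27 (5Z)-3-[(tert-butyldiphenylsilyloxy)methyl]-5-[(2S,6E,10E)-13-(furan-3-yl)-2,6,10-trimethyltrideca-6,10-dien-1-ylidene]furan-2(5H)-one
Product: 28 (5Z)-5-[(2S,6E,10E)-13-(furan-3-yl)-2,6,10-trimethyltrideca-6,10-dien-1-ylidene]-3-(hydroxymethyl)furan-2(5H)-one
Conditions: HF·pyridine, pyridine, THF, 0 → 20 °C
Reagents that add atoms: none
Why: Fluoride-driven desilylation under buffered, weakly acidic conditions, which should spare the base-sensitive Z-ylidene lactone, its allylic stereocentre and the acid-sensitive furan.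

**Compound list**

1 | furan-3-ylmethanol (3-furanmethanol) | OCc1ccoc1 | starting material
2 | lithium (2-lithiofuran-3-yl)methanolate | [Li]OCc1ccoc1[Li] | intermediate
3 | trimethyl{3-[(trimethylsilyloxy)methyl]furan-2-yl}silane | C[Si](C)(C)OCc1ccoc1[Si](C)(C)C | intermediate
4 | [2-(trimethylsilyl)furan-3-yl]methanol | OCc1ccoc1[Si](C)(C)C | intermediate
5 | tert-butyl(diphenyl){[2-(trimethylsilyl)furan-3-yl]methoxy}silane | CC(C)(C)[Si](OCc1ccoc1[Si](C)(C)C)(c1ccccc1)c1ccccc1 | intermediate
6 | (S)-2-methylbutane-1,4-diol | OCC[C@H](C)CO | starting material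
7 | (S)-4-(tert-butyldimethylsilyloxy)-2-methylbutan-1-ol | CC(C)(C)[Si](C)(C)OCC[C@H](C)CO | intermediate
8 | tert-butyl{[(3S)-4-iodo-3-methylbutyl]oxy}dimethylsilane | CC(C)(C)[Si](C)(C)OCC[C@H](C)CI | intermediate
9 | {4-[(tert-butyldiphenylsilyloxy)methyl]-5-(trimethylsilyl)furan-2-yl}lithium | CC(C)(C)[Si](OCc1cc([Li])oc1[Si](C)(C)C)(c1ccccc1)c1ccccc1 | intermediate
10 | 5-[(2S)-4-(tert-butyldimethylsilyloxy)-2-methylbutyl]-3-[(tert-butyldiphenylsilyloxy)methyl]-2-(trimethylsilyl)furan | CC(C)(C)[Si](C)(C)OCC[C@H](C)Cc1cc(CO[Si](c2ccccc2)(c2ccccc2)C(C)(C)C)c([Si](C)(C)C)o1 | intermediate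
11 | (3S)-4-{4-[(tert-butyldiphenylsilyloxy)methyl]-5-(trimethylsilyl)furan-2-yl}-3-methylbutan-1-ol | OCC[C@H](C)Cc1cc(CO[Si](c2ccccc2)(c2ccccc2)C(C)(C)C)c([Si](C)(C)C)o1 | intermediate
12 | (3S)-4-{4-[(tert-butyldiphenylsilyloxy)methyl]-5-(trimethylsilyl)furan-2-yl}-3-methylbutyl methanesulfonate | CS(=O)(=O)OCC[C@H](C)Cc1cc(CO[Si](c2ccccc2)(c2ccccc2)C(C)(C)C)c([Si](C)(C)C)o1 | intermediate
13 | 5-[(2R)-4-bromo-2-methylbutyl]-3-[(tert-butyldiphenylsilyloxy)methyl]-2-(trimethylsilyl)furan | BrCC[C@H](C)Cc1cc(CO[Si](c2ccccc2)(c2ccccc2)C(C)(C)C)c([Si](C)(C)C)o1 | intermediate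
14 | geranyl acetate, (2E)-3,7-dimethylocta-2,6-dien-1-yl acetate | CC(C)=CCC/C(C)=C/COC(C)=O | starting material
15 | (2E,6E)-8-hydroxy-3,7-dimethylocta-2,6-dien-1-yl acetate | OC/C(C)=C/CC/C(C)=C/COC(C)=O | intermediate
16 | (2E,6E)-8-bromo-3,7-dimethylocta-2,6-dien-1-yl acetate | BrC/C(C)=C/CC/C(C)=C/COC(C)=O | intermediate
17 | [(3R)-4-{4-[(tert-butyldiphenylsilyloxy)methyl]-5-(trimethylsilyl)furan-2-yl}-3-methylbutyl]magnesium bromide | Br[Mg]CC[C@H](C)Cc1cc(CO[Si](c2ccccc2)(c2ccccc2)C(C)(C)C)c([Si](C)(C)C)o1 | intermediate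
18 | (2E,6E,11S)-12-{4-[(tert-butyldiphenylsilyloxy)methyl]-5-(trimethylsilyl)furan-2-yl}-3,7,11-trimethyldodeca-2,6-dien-1-yl acetate | CC(=O)OC/C=C(\C)CC/C=C(\C)CCC[C@H](C)Cc1cc(CO[Si](c2ccccc2)(c2ccccc2)C(C)(C)C)c([Si](C)(C)C)o1 | intermediate
19 | 3-(chloromethyl)furan | ClCc1ccoc1 | intermediate
20 | (furan-3-ylmethyl)magnesium chloride | Cl[Mg]Cc1ccoc1 | intermediate
21 | 3-[(tert-butyldiphenylsilyloxy)methyl]-5-[(2S,6E,10E)-13-(furan-3-yl)-2,6,10-trimethyltrideca-6,10-dien-1-yl]-2-(trimethylsilyl)furan | C/C(=C\CCc1ccoc1)CC/C=C(\C)CCC[C@H](C)Cc1cc(CO[Si](c2ccccc2)(c2ccccc2)C(C)(C)C)c([Si](C)(C)C)o1 | intermediate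
22 | 6-[(tert-butyldiphenylsilyloxy)methyl]-4-[(2S,6E,10E)-13-(furan-3-yl)-2,6,10-trimethyltrideca-6,10-dien-1-yl]-1-(trimethylsilyl)-2,3,7-trioxabicyclo[2.2.1]hept-5-ene | C/C(=C\CCc1ccoc1)CC/C=C(\C)CCC[C@H](C)CC12OOC([Si](C)(C)C)(O1)C(CO[Si](c3ccccc3)(c3ccccc3)C(C)(C)C)=C2 | intermediate
23 | trimethylsilyl (2Z,6S,10E,14E)-2-[(tert-butyldiphenylsilyloxy)methyl]-17-(furan-3-yl)-6,10,14-trimethyl-4-oxoheptadeca-2,10,14-trienoate | C/C(=C\CCc1ccoc1)CC/C=C(\C)CCC[C@H](C)CC(=O)/C=C(/CO[Si](c1ccccc1)(c1ccccc1)C(C)(C)C)C(=O)O[Si](C)(C)C | intermediate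
24 | (2Z,6S,10E,14E)-2-[(tert-butyldiphenylsilyloxy)methyl]-17-(furan-3-yl)-6,10,14-trimethyl-4-oxoheptadeca-2,10,14-trienoic acid | C/C(=C\CCc1ccoc1)CC/C=C(\C)CCC[C@H](C)CC(=O)/C=C(/CO[Si](c1ccccc1)(c1ccccc1)C(C)(C)C)C(=O)O | intermediate
25 | 3-[(tert-butyldiphenylsilyloxy)methyl]-5-[(2S,6E,10E)-13-(furan-3-yl)-2,6,10-trimethyltrideca-6,10-dien-1-yl]-5-hydroxyfuran-2(5H)-one, both C5 epimers | C/C(=C\CCc1ccoc1)CC/C=C(\C)CCC[C@H](C)CC1(O)C=C(CO[Si](c2ccccc2)(c2ccccc2)C(C)(C)C)C(=O)O1 | intermediate
26 | C5 methanesulfonate of 25 | C/C(=C\CCc1ccoc1)CC/C=C(\C)CCC[C@H](C)CC1(OS(C)(=O)=O)C=C(CO[Si](c2ccccc2)(c2ccccc2)C(C)(C)C)C(=O)O1 | intermediate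
27 | (5Z)-3-[(tert-butyldiphenylsilyloxy)methyl]-5-[(2S,6E,10E)-13-(furan-3-yl)-2,6,10-trimethyltrideca-6,10-dien-1-ylidene]furan-2(5H)-one | C/C(=C\CCc1ccoc1)CC/C=C(\C)CCC[C@H](C)/C=C1/C=C(CO[Si](c2ccccc2)(c2ccccc2)C(C)(C)C)C(=O)O1 | intermediate
28 | (5Z)-5-[(2S,6E,10E)-13-(furan-3-yl)-2,6,10-trimethyltrideca-6,10-dien-1-ylidene]-3-(hydroxymethyl)furan-2(5H)-one | C/C(=C\CCc1ccoc1)CC/C=C(\C)CCC[C@H](C)/C=C1/C=C(CO)C(=O)O1 | target

**Summary**

Total step count: 15. Longest linear sequence: 10 steps (steps 1, 2, 5, 6, 7, 10, 12, 13, 14, 15; the branch from the diol through steps 3 and 4 is equally long).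

Steps most likely to fail:

Step 13. Site selectivity may be lost: singlet oxygen may add to the far furan ring at a competitive rate, or the alkenes may undergo the ene reaction, so that over-oxidation consumes the mono-oxidised product. The fallback oxidises before the second furan exists. It sets out from 18, which is photooxygenated under the conditions of step 13 to the hydroxybutenolide acetate F1 and dehydrated as in step 14 to the Z-ylidene lactone acetate F2. The furylmethyl carbon is then attached by a lactone-tolerant Pd-catalysed allyl–benzyl cross-coupling of Negishi type: Grignard reagent 20 is transmetalated with ZnCl2 to (furan-3-ylmethyl)zinc chloride F3, which is coupled with F2 using Pd(PPh3)4 (5 mol%) in THF at 20 °C. Reaction at the primary allyl terminus should give 27, where the route is rejoined.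

Step 10. The Grignard reagent may attack the γ-carbon of the allylic bromide (allylic transposition), add to the acetate carbonyl, or be lost to homocoupling while it is formed. The fallback replaces the organomagnesium by a sulfone-stabilised carbanion, which alkylates allylic halides only at the halide-bearing carbon. It sets out from 13, which is treated with PhSO2Na in DMF at 60 °C to give the sulfone F4. Deprotonation with n-BuLi in THF at −78 °C gives the lithiated sulfone F5, and alkylation with 16 at −78 °C gives the sulfonyl acetate F6. Reductive desulfonylation with sodium amalgam (Na/Hg) and Na2HPO4 in MeOH/THF at −20 °C returns to 18.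

Step 5. Substitution at the β-branched primary iodide may be slow, so that elimination and proton transfer to the furyllithium take over and conversion stays low. The fallback forms the same bond by Negishi cross-coupling. It sets out from 9 and 8. Quenching 9 with 1,2-diiodoethane at −78 °C gives the iodofuran F7. Zinc insertion into 8 (Zn dust, LiCl, THF, 40 °C) gives the alkylzinc iodide F8. Coupling of F7 and F8 with Pd(OAc)2 and 2-dicyclohexylphosphino-2′,6′-dimethoxybiphenyl in THF at 40 °C returns to 10.

**Further compounds**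

F1 | step 13 | (2E,6E,11S)-12-{4-[(tert-butyldiphenylsilyloxy)methyl]-2-hydroxy-5-oxo-2,5-dihydrofuran-2-yl}-3,7,11-trimethyldodeca-2,6-dien-1-yl acetate, both lactol epimers | CC(=O)OC/C=C(\C)CC/C=C(\C)CCC[C@H](C)CC1(O)C=C(CO[Si](c2ccccc2)(c2ccccc2)C(C)(C)C)C(=O)O1
F2 | step 13 | (2E,6E,11S,12Z)-12-{4-[(tert-butyldiphenylsilyloxy)methyl]-5-oxofuran-2(5H)-ylidene}-3,7,11-trimethyldodeca-2,6-dien-1-yl acetate | CC(=O)OC/C=C(\C)CC/C=C(\C)CCC[C@H](C)/C=C1/C=C(CO[Si](c2ccccc2)(c2ccccc2)C(C)(C)C)C(=O)O1
F3 | step 13 | (furan-3-ylmethyl)zinc chloride | Cl[Zn]Cc1ccoc1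
F4 | step 10 | 3-[(tert-butyldiphenylsilyloxy)methyl]-5-[(2R)-2-methyl-4-(phenylsulfonyl)butyl]-2-(trimethylsilyl)furan | O=S(=O)(CC[C@H](C)Cc1cc(CO[Si](c2ccccc2)(c2ccccc2)C(C)(C)C)c([Si](C)(C)C)o1)c1ccccc1
F5 | step 10 | α-lithio derivative of F4, lithium on the carbon that bears the sulfonyl group | [Li]C(C[C@H](C)Cc1cc(CO[Si](c2ccccc2)(c2ccccc2)C(C)(C)C)c([Si](C)(C)C)o1)S(=O)(=O)c1ccccc1
F6 | step 10 | (2E,6E,11R)-12-{4-[(tert-butyldiphenylsilyloxy)methyl]-5-(trimethylsilyl)furan-2-yl}-3,7,11-trimethyl-9-(phenylsulfonyl)dodeca-2,6-dien-1-yl acetate, both C9 epimers | CC(=O)OC/C=C(\C)CC/C=C(\C)CC(C[C@H](C)Cc1cc(CO[Si](c2ccccc2)(c2ccccc2)C(C)(C)C)c([Si](C)(C)C)o1)S(=O)(=O)c1ccccc1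
F7 | step 5 | tert-butyl{[5-iodo-2-(trimethylsilyl)furan-3-yl]methoxy}diphenylsilane | CC(C)(C)[Si](OCc1cc(I)oc1[Si](C)(C)C)(c1ccccc1)c1ccccc1
F8 | step 5 | [(2S)-4-(tert-butyldimethylsilyloxy)-2-methylbutyl]zinc iodide | CC(C)(C)[Si](C)(C)OCC[C@H](C)C[Zn]I
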